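**Retrosynthetic overview**

1. Target 25 comes from dienone 24 by conjugate reduction (sets C7); 24 comes from enone 21 by α-iodination and Stille isopropenylation.
2. Ring B (C5-C6-C7-C8-C9-C10) is closed last, at C6=C7, by aldol condensation of a C8 methyl ketone onto the C6 aldehyde; C8-C9 is made by adding 1-ethoxyvinyllithium to a C9 aldehyde (sets C9).
3. Ring A (C1-C2-C3-C4-C5-C10) is made first by a catalytic enantioselective Diels–Alder reaction that forms C3-C4 and C5-C10. The strategy rests on C15-C4-C5(C14)-C6 being the carbon skeleton of (E)-2-methylbut-2-enal: its E geometry becomes the cis relation of the C4 and C5 methyl groups.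
4. The diene carries C9 as CH2OPMB and the future C3 oxygen as SiMe2Ph (Tamao–Fleming, retention); it is made in two steps from (E)-pent-2-en-4-yn-1-ol.
5. Ring order: ring A (step 3), then ring B (step 13).

Key step: step 3

Convention: eremophilane numbering of the target is used for every intermediate; β is the face of the C14 and C15 methyl groups, α the opposite face.

Assumption: the (R)-oxazaborolidinium ion is taken to expose the Si face at C5 of the bound enal (priority CHO > C4 > CH3), by analogy with the accepted model for 2-substituted enals; if the sense proves opposite, the (S)-catalyst is used.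

**Route**

Step 1
Reactants: 1 (E)-pent-2-en-4-yn-1-ol; 2 4-methoxybenzyl chloride
Product: 3 (E)-1-[(4-methoxybenzyl)oxy]pent-2-en-4-yne
Conditions: NaH, n-Bu4NI (cat.), THF/DMF, 0 °C → rt
Reagents that add atoms: none
Why: Williamson ether synthesis, in which the alkoxide (the alcohol is far more acidic than the alkyne C–H) displaces chloride from the benzylic halide; no stereocenter is involved.

Step 2
Reactants: 3 (E)-1-[(4-methoxybenzyl)oxy]pent-2-en-4-yne; 4 dimethylphenylsilane
Product: 5 (2E,4E)-5-[dimethyl(phenyl)silyl]penta-2,4-dienyl 4-methoxybenzyl ether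
Conditions: Pt2[(CH2=CHSiMe2)2O]3 (0.5 mol%), P(t-Bu)3 (1 mol%), THF, rt
Reagents that add atoms: none
Why: Platinum-catalysed hydrosilylation of a terminal alkyne, in which syn addition of Si–H with silicon at the terminal carbon should give the (E)-vinylsilane and the bulky phosphine suppresses the internal isomer, so the (2E,4E)-diene results.

Step 3
Reactants: 5 (2E,4E)-5-[dimethyl(phenyl)silyl]penta-2,4-dienyl 4-methoxybenzyl ether; 6 tiglic aldehyde, (E)-2-methylbut-2-enal
Product: 7 ring A cyclohexene carbaldehyde: C1=C2 alkene, 4β,5β-dimethyl, 5α-CHO (C6), 3α-SiMe2Ph, 10α-CH2OPMB (C9)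
Conditions: (R)-3,3-diphenyl-1-(2-methylphenyl)tetrahydro-1H,3H-pyrrolo[1,2-c][1,3,2]oxazaborole (20 mol%), Tf2NH (16 mol%), excess enal, CH2Cl2, −78 → −20 °C
Reagents that add atoms: none
Why: The s-trans enal is bound through its carbonyl oxygen to the cationic boron (formyl C–H in contact with the ring oxygen) and undergoes a concerted, asynchronous [4+2] cycloaddition in which the C3–C4 bond runs ahead of the C5–C10 bond; the closest known reaction type is the oxazaborolidinium-catalysed Diels–Alder reaction of 2-methyl-2-enals with acyclic dienes, applied here to a new diene. Ring A closes by intermolecular [4+2] cycloaddition, both new ring bonds being made in this one step. C4 and C5 keep the E geometry of the dienophile (suprafacial addition), so the two methyl groups end up cis; C3 and C10 follow from the (E,E) geometry of the diene and the endo position of the formyl group, which places SiMe2Ph, CH2OPMB and CHO on one face; the absolute sense comes from the catalyst, whose aryl group covers one face of the bound enal so that the diene adds to the Si face at C5. The step needs regioselectivity (C4 to the silyl-bearing terminus, C5 to the alkyl-bearing terminus), endo selectivity and facial selectivity. Regiochemistry is secured by the substrate: the CH2OPMB group stabilises positive charge building at C10, the C3–Si bond stabilises charge at C2 (β-silicon effect), and the less hindered diene terminus meets the carbon that becomes quaternary. Endo selectivity is expected because an acyclic diene has no bridging CH2 to clash with the α-methyl group, and the slight excess of oxazaborolidine over Tf2NH keeps free acid away from the PMB ether and the allylsilane.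

Step 4
Reactants: 7 ring A cyclohexene carbaldehyde
Product: 8 ring A cyclohexane carbaldehyde: as 7 with C1–C2 saturated
Conditions: H2 (1 atm), 5% Pt/C, EtOAc, rt
Reagents that add atoms: none
Why: Heterogeneous catalytic hydrogenation of the cis-disubstituted C1=C2 alkene, which at 1 atm over Pt on carbon should leave the PMB ether, the arylsilane and the hindered aldehyde untouched; no stereocenter is formed.

Step 5
Reactants: 8 ring A cyclohexane carbaldehyde
Product: 9 C6 1,3-dioxolane of 8 (3α-SiMe2Ph, 10α-CH2OPMB)
Conditions: ethylene glycol, PPTS (cat.), PhH, reflux (Dean–Stark)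
Reagents that add atoms: ethylene glycol, OCCO
Why: Acid-catalysed acetalisation with azeotropic removal of water, which masks the non-enolisable C6 aldehyde (C5 is quaternary and cannot epimerise) for the oxidation and organolithium steps; PPTS is too weak to cleave the PMB ether.

Step 6
Reactants: 9 C6 1,3-dioxolane with 3α-SiMe2Ph
Product: 10 3α-alcohol (C6 dioxolane, C9 PMB ether)
Conditions: KH, t-BuOOH, DMF, 0 °C → rt; then n-Bu4NF, 70 °C
Reagents that add atoms: tert-butyl hydroperoxide, CC(C)(C)OO
Why: Tamao–Fleming oxidation in its basic variant, in which the peroxide anion displaces the phenyl group from silicon (lost as benzene) and, after fluoride activation, C3 shifts from silicon to oxygen with retention, giving the 3α-alcohol; the basic medium spares the dioxolane and the PMB ether, which acidic Fleming conditions would not.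

Step 7
Reactants: 10 3α-alcohol; 11 tiglic acid, (E)-2-methylbut-2-enoic acid
Product: 12 3α-tiglate (C6 dioxolane, C9 PMB ether)
Conditions: DCC, DMAP, CH2Cl2, rt
Reagents that add atoms: none
Why: Steglich esterification, in which the acylpyridinium ion formed from the O-acylisourea acylates the equatorial secondary C3 hydroxyl; the E geometry of the acid and the C3 configuration are not touched.

Step 8
Reactants: 12 3α-tiglate with C9 PMB ether
Product: 13 C9 primary alcohol (3α-tiglate, C6 dioxolane)
Conditions: DDQ, CH2Cl2/pH 7 phosphate buffer (10:1), 0 °C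
Reagents that add atoms: none
Why: Oxidative cleavage of the PMB ether (hydride abstraction to an oxocarbenium ion, then hydrolysis), to which the tiglate and dioxolane are inert; the buffer prevents acid-catalysed exchange between the free C9 hydroxyl and the neighbouring acetal.

Step 9
Reactants: 13 C9 primary alcohol
Product: 14 C9 aldehyde (10α-CHO, 3α-tiglate, C6 dioxolane)
Conditions: Dess–Martin periodinane, pyridine, CH2Cl2, 0 °C → rt
Reagents that add atoms: none
Why: Dess–Martin oxidation of a primary alcohol, buffered with pyridine so that C10 (now α to an aldehyde) and the dioxolane stay intact; the aldehyde is used directly.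

Step 10
Reactants: 14 C9 aldehyde; 15 ethyl vinyl ether
Product: 17 (9R)-carbinol bearing the 1-ethoxyvinyl group at C9, via 1-ethoxyvinyllithium 16 (not isolated)
Conditions: t-BuLi, excess 15, THF, −78 → 0 °C; then 14, THF, −78 °C; H2O
Reagents that add atoms: none
Why: Addition of an acyl anion equivalent (α-lithiated enol ether) to the aldehyde under Felkin–Anh control, the nucleophile entering anti to the quaternary C5 and past H10, which should give the 9R configuration (9β in the target); at −78 °C addition to the aldehyde should outrun attack on the hindered conjugated tiglate and α-deprotonation at C10.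

Step 11
Reactants: 17 (9R)-carbinol; 18 3-methylbut-2-enoic acid (senecioic acid)
Product: 19 (9R)-senecioate with the 1-ethoxyvinyl group and C6 dioxolane
Conditions: DCC, DMAP, CH2Cl2, 0 °C → rt
Reagents that add atoms: none
Why: Steglich esterification under non-acidic conditions, so that the enol ether and the dioxolane survive and O9 is capped before C6 is unmasked (a free C9 hydroxyl would form a cyclic acetal with C6); C9 is not touched.

Step 12
Reactants: 19 (9R)-senecioate
Product: 20 keto aldehyde: C6 aldehyde on C5, C8 methyl ketone, 9-senecioate, 3α-tiglate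
Conditions: 1 M HCl, THF, rt → 45 °C
Reagents that add atoms: water, O
Why: Acid hydrolysis of the enol ether (fast, gives the C8 methyl ketone) and of the dioxolane (gives the C6 aldehyde), which the two conjugated esters tolerate in dilute acid; no stereocenter changes.

Step 13
Reactants: 20 keto aldehyde
Product: 21 bicyclic enone: 3α-tigloyloxy-9β-senecioyloxy-10βH-eremophil-6-en-8-one lacking the C7 substituent (C6=C7, C7–H)
Conditions: Bn2NH·CF3CO2H (1 equiv), PhH, 60 °C
Reagents that add atoms: none
Why: Intramolecular aldol condensation (6-(enolendo)-exo-trig), in which only the C7 methyl group can reach the non-enolisable C6 aldehyde through a six-membered ring and dehydration gives the C6=C7 enone and closes ring B; the mild ammonium salt should leave C9 alone, and its 9β (equatorial) configuration is in any case the stable one.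

Step 14
Reactants: 21 bicyclic enone
Product: 22 7-iodo enone
Conditions: I2, pyridine, CH2Cl2, 0 °C → rt
Reagents that add atoms: iodine, II
Why: Johnson α-iodination of an enone (reversible addition of pyridine at C6, iodination of the enolate at C7, elimination), a reaction type that works on 4,4-disubstituted cyclohexenones, which the quaternary C5 mimics; esters and C9 are not affected.

Step 15
Reactants: 22 7-iodo enone; 23 tributyl(prop-1-en-2-yl)stannane
Product: 24 cross-conjugated dienone: 7-isopropenyl-6-en-8-one
Conditions: Pd(PPh3)4 (5 mol%), CuI (10 mol%), DMF, 45 °C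
Reagents that add atoms: none
Why: Stille coupling (oxidative addition into the C7–I bond, copper-assisted transmetallation, reductive elimination) under neutral conditions that spare both esters and the C9 stereocenter.

Step 16
Reactants: 24 cross-conjugated dienone
Product: 25 target, 3α-[(E)-2-methylbut-2-enoyloxy]-9β-(3-methylbut-2-enoyloxy)-7β-isopropenyl-10βH-eremophil-11-en-8-one (CNP0375730.1)
Conditions: [(Ph3P)CuH]6 (0.4 equiv), H2O (3 equiv), PhH/THF, rt, Ar
Reagents that add atoms: none
Why: Conjugate reduction with a phosphine copper hydride, in which hydride adds to C6 (the only position that leads to an enolate) and the copper dienolate is protonated at C7, the α-carbon, from the axial direction, so the isopropenyl group takes the equatorial 7β position, which is also the more stable epimer; the two enoate esters should react far more slowly than the ketone-activated alkene.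

**Compound list**

1 | (E)-pent-2-en-4-yn-1-ol | C#C/C=C/CO | starting material
2 | 4-methoxybenzyl chloride | COc1ccc(CCl)cc1 | starting material
3 | (E)-1-[(4-methoxybenzyl)oxy]pent-2-en-4-yne | COc1ccc(COC/C=C/C#C)cc1 | intermediate
4 | dimethylphenylsilane | C[SiH](C)c1ccccc1 | starting material
5 | (2E,4E)-5-[dimethyl(phenyl)silyl]penta-2,4-dienyl 4-methoxybenzyl ether | COc1ccc(COC/C=C/C=C/[Si](C)(C)c2ccccc2)cc1 | intermediate
6 | tiglic aldehyde, (E)-2-methylbut-2-enal | C/C=C(\C)C=O | starting material
7 | ring A cyclohexene carbaldehyde (C1=C2; 4β,5β-dimethyl; 5α-CHO; 3α-SiMe2Ph; 10α-CH2OPMB) | O=C[C@@]1(C)[C@H](C=C[C@@H]([Si](C)(C)c2ccccc2)[C@@H]1C)COCc1ccc(OC)cc1 | intermediate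
8 | ring A cyclohexane carbaldehyde (7 with C1–C2 saturated) | O=C[C@@]1(C)[C@H](CC[C@@H]([Si](C)(C)c2ccccc2)[C@@H]1C)COCc1ccc(OC)cc1 | intermediate
9 | C6 1,3-dioxolane of 8 | O1CCOC1[C@@]2(C)[C@H](CC[C@@H]([Si](C)(C)c3ccccc3)[C@@H]2C)COCc2ccc(OC)cc2 | intermediate
10 | 3α-alcohol (C6 dioxolane, C9 PMB ether) | O1CCOC1[C@@]2(C)[C@H](CC[C@@H](O)[C@@H]2C)COCc2ccc(OC)cc2 | intermediate
11 | tiglic acid, (E)-2-methylbut-2-enoic acid | C/C=C(\C)C(=O)O | starting material
12 | 3α-tiglate (C6 dioxolane, C9 PMB ether) | O1CCOC1[C@@]2(C)[C@H](CC[C@@H](OC(=O)/C(C)=C/C)[C@@H]2C)COCc2ccc(OC)cc2 | intermediate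
13 | C9 primary alcohol (3α-tiglate, C6 dioxolane) | O1CCOC1[C@@]2(C)[C@H](CC[C@@H](OC(=O)/C(C)=C/C)[C@@H]2C)CO | intermediate
14 | C9 aldehyde (3α-tiglate, C6 dioxolane) | O1CCOC1[C@@]2(C)[C@H](CC[C@@H](OC(=O)/C(C)=C/C)[C@@H]2C)C=O | intermediate
15 | ethyl vinyl ether | C=COCC | starting material
16 | 1-ethoxyvinyllithium | [Li]C(=C)OCC | intermediate
17 | (9R)-carbinol with 1-ethoxyvinyl group at C9 | O1CCOC1[C@@]2(C)[C@H](CC[C@@H](OC(=O)/C(C)=C/C)[C@@H]2C)[C@@H](O)C(=C)OCC | intermediate
18 | 3-methylbut-2-enoic acid (senecioic acid) | CC(C)=CC(=O)O | starting material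
19 | (9R)-senecioate with 1-ethoxyvinyl group and C6 dioxolane | O1CCOC1[C@@]2(C)[C@H](CC[C@@H](OC(=O)/C(C)=C/C)[C@@H]2C)[C@@H](OC(=O)C=C(C)C)C(=C)OCC | intermediate
20 | keto aldehyde (C6 aldehyde, C8 methyl ketone, 9-senecioate, 3α-tiglate) | O=C[C@@]1(C)[C@H](CC[C@@H](OC(=O)/C(C)=C/C)[C@@H]1C)[C@@H](OC(=O)C=C(C)C)C(C)=O | intermediate
21 | bicyclic enone (C6=C7, 8-one, 9β-senecioate, 3α-tiglate, 10βH) | C1=C[C@@]2(C)[C@H](CC[C@@H](OC(=O)/C(C)=C/C)[C@@H]2C)[C@@H](OC(=O)C=C(C)C)C1=O | intermediate
22 | 7-iodo enone | IC1=C[C@@]2(C)[C@H](CC[C@@H](OC(=O)/C(C)=C/C)[C@@H]2C)[C@@H](OC(=O)C=C(C)C)C1=O | intermediate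
23 | tributyl(prop-1-en-2-yl)stannane | C=C(C)[Sn](CCCC)(CCCC)CCCC | starting material
24 | 7-isopropenyl dienone | C=C(C)C1=C[C@@]2(C)[C@H](CC[C@@H](OC(=O)/C(C)=C/C)[C@@H]2C)[C@@H](OC(=O)C=C(C)C)C1=O | intermediate
25 | CNP0375730.1, 3α-tigloyloxy-9β-senecioyloxy-7β-isopropenyl-10βH-eremophil-11-en-8-one | C=C(C)[C@H]1C[C@@]2(C)[C@H](CC[C@@H](OC(=O)/C(C)=C/C)[C@@H]2C)[C@@H](OC(=O)C=C(C)C)C1=O | target

**Step count**

Total: 16 steps. Longest linear sequence: 16 steps (from 1).

**Steps most likely to fail**

Step 3 (Diels–Alder). What may go wrong: the hindered trisubstituted enal may bind the boron cation too weakly for turnover at low temperature, so that the cycloaddition stalls or runs through an unselective background path with loss of facial control. The fallback sets out from 5 and 6 and gives up catalytic induction for resolution. A Me2AlCl-promoted Diels–Alder reaction (20 mol%, CH2Cl2, −78 → −20 °C) should give the racemic adduct, that is 7 together with its enantiomer F1. Condensation of the racemate with (1S,2S)-N,N'-dimethyl-1,2-diphenylethane-1,2-diamine (molecular sieves, Et2O, rt) should give the diastereomeric imidazolidine of 7 F2 and the imidazolidine of the enantiomer F3, which are separated by chromatography. Mild hydrolysis of the first (aqueous AcOH/NaOAc, Et2O, 0 °C) returns enantiopure 7, and the route resumes at step 4.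

Step 16 (conjugate reduction). What may go wrong: hydride transfer to the hindered C6 may be slow, so that the conjugated esters are attacked, or the dienolate is protonated at the terminal carbon of the isopropenyl group and the double bond moves into conjugation with the ketone. The fallback sets out from enone 21 and forms the C7–C11 bond after the reduction instead of before it. RhCl(PPh3)3-catalysed 1,4-hydrosilylation with Et3SiH (PhH, 50 °C) should give the triethylsilyl enol ether F4, with the enol double bond fixed at C7=C8. Palladium-catalysed alkenylation of the derived tin enolate (Bu3SnF, 2-bromopropene, PdCl2[P(o-tol)3]2, PhH, reflux) joins C7 to the isopropenyl carbon with the alkene already out of conjugation; the substituent is expected in the equatorial 7β position. This arrives at 25 and replaces steps 14 to 16.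

Step 10 (addition to the C9 aldehyde). What may go wrong: poor facial selectivity, because chelation through a dioxolane oxygen competes with the Felkin–Anh path, so that the C9 epimer is formed beside 17. The fallback sets out from 14, accepts the epimeric addition product, the (9S)-carbinol F5, and replaces kinetic control at C9 by thermodynamic control. F5 is taken through steps 11 to 13 unchanged, to the (9S)-senecioate F6, the 9-epi keto aldehyde F7 and the 9-epi enone F8. In F8 the ester is axial and syn to C4, and C9–H is the only enolisable position (C5 is quaternary). Equilibration with DBU (cat., toluene, rt → 50 °C) through the C8 dienolate should therefore move the ester to the equatorial 9β position, which is 21, and the route resumes at step 14.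

Further compounds

F1 | step 3 | enantiomer of 7 (formed with 7 as the racemate) | O=C[C@]1(C)[C@@H](C=C[C@H]([Si](C)(C)c2ccccc2)[C@H]1C)COCc1ccc(OC)cc1
F2 | step 3 | imidazolidine of 7 with (1S,2S)-N,N'-dimethyl-1,2-diphenylethane-1,2-diamine | CN1[C@@H](c2ccccc2)[C@H](c2ccccc2)N(C)C1[C@@]3(C)[C@H](C=C[C@@H]([Si](C)(C)c4ccccc4)[C@@H]3C)COCc3ccc(OC)cc3
F3 | step 3 | imidazolidine of the enantiomer of 7 with the same diamine | CN1[C@@H](c2ccccc2)[C@H](c2ccccc2)N(C)C1[C@]3(C)[C@@H](C=C[C@H]([Si](C)(C)c4ccccc4)[C@H]3C)COCc3ccc(OC)cc3
F4 | step 16 | triethylsilyl enol ether (C7=C8) of the saturated ketone from 21 | CC[Si](CC)(CC)OC1=CC[C@@]2(C)[C@H](CC[C@@H](OC(=O)/C(C)=C/C)[C@@H]2C)[C@H]1OC(=O)C=C(C)C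
F5 | step 10 | (9S)-carbinol, C9 epimer of 17 | O1CCOC1[C@@]2(C)[C@H](CC[C@@H](OC(=O)/C(C)=C/C)[C@@H]2C)[C@H](O)C(=C)OCC
F6 | step 10 | (9S)-senecioate, C9 epimer of 19 | O1CCOC1[C@@]2(C)[C@H](CC[C@@H](OC(=O)/C(C)=C/C)[C@@H]2C)[C@H](OC(=O)C=C(C)C)C(=C)OCC
F7 | step 10 | 9-epi keto aldehyde, C9 epimer of 20 | O=C[C@@]1(C)[C@H](CC[C@@H](OC(=O)/C(C)=C/C)[C@@H]1C)[C@H](OC(=O)C=C(C)C)C(C)=O
F8 | step 10 | 9-epi enone, C9 epimer of 21 | C1=C[C@@]2(C)[C@H](CC[C@@H](OC(=O)/C(C)=C/C)[C@@H]2C)[C@H](OC(=O)C=C(C)C)C1=O
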